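**Plan**
- Retrosynthesis: the C6 phenol is masked as a benzyl ether; the pyran ring is then cut at C4–C4a and C8a–O1 together, leaving an aryl iodide (iodine on C8a) and a C20 chain with a primary bromide (C4) and a tertiary alcohol (O1 on C2). The chain goes back through C4–Br and C3–H to the 2,3-epoxide of phytol.
- Enabling feature: C4–C4a and C8a–O1 end on adjacent carbons of the benzene ring, the C8 methyl blocks the second ortho position, and O1 sits on a fully substituted C2. An ortho C–H alkylation with ipso C–O coupling can therefore build the six-membered pyran ring onto the intact arene.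
- Forward order: phytol is epoxidised, reduced to the 1,3-diol and brominated at the primary carbon; 4-iodo-3-methylphenol is benzylated; the fragments are joined and the pyran ring (the only ring formed) is closed in one palladium/norbornene operation; hydrogenolysis frees the phenol.
- Stereochemistry: C4' and C8' are C7 and C11 of natural phytol. C2 is set by tartrate-controlled epoxidation of the phytol double bond, and its C–O bond is never broken afterwards.

Key step: step 5

Assumption: commercial natural phytol of (2E,7R,11R) configuration and high E purity is used; chroman numbering (O1, C2–C4, C4a, C5–C8, C8a, side chain C1'–C13') is applied to the target and to the atoms that end up in it.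

**Step 1**
Reactants: 1 natural phytol, (2E,7R,11R)-3,7,11,15-tetramethylhexadec-2-en-1-ol
Product: 2 (2R,3R)-2,3-epoxyphytol, [(2R,3R)-3-methyl-3-[(4R,8R)-4,8,12-trimethyltridecyl]oxiran-2-yl]methanol
Conditions: Ti(OiPr)4 (10 mol %), D-(−)-diethyl tartrate (12 mol %), t-BuOOH, 4 Å molecular sieves, CH2Cl2, −20 °C
Reagents that add atoms: tert-butyl hydroperoxide, CC(C)(C)OO
Why: Katsuki–Sharpless asymmetric epoxidation of an (E)-3,3-disubstituted allylic alcohol is reagent-controlled, and the D-(−)-tartrate should give the (2R,3R) epoxide (the mirror-image series of the (2S,3S) epoxides that geraniol-type alcohols give with L-(+)-tartrate), so C3, the future C2 of the chroman, is set here without influence from the remote C7 and C11 centres.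

**Step 2**
Reactants: 2 (2R,3R)-2,3-epoxyphytol
Product: 3 (3R,7R,11R)-3,7,11,15-tetramethylhexadecane-1,3-diol
Conditions: NaAlH2(OCH2CH2OCH3)2, THF, 0 °C to rt; aq. KNaC4H4O6 work-up
Reagents that add atoms: none
Why: Reductive opening of a 2,3-epoxy alcohol by the aluminate: the C1 alkoxide binds aluminium and hydride is delivered intramolecularly to C2, which is also the less substituted epoxide carbon, so the 1,3-diol should result with the C3–O bond and its R configuration untouched.

**Step 3**
Reactants: 3 (3R,7R,11R)-3,7,11,15-tetramethylhexadecane-1,3-diol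
Product: 4 (3R,7R,11R)-1-bromo-3,7,11,15-tetramethylhexadecan-3-ol
Conditions: CBr4, PPh3, CH2Cl2, 0 °C
Reagents that add atoms: tetrabromomethane, BrC(Br)(Br)Br
Why: Appel reaction: only the unhindered primary hydroxyl is activated as an alkoxyphosphonium ion and displaced by bromide in an SN2 step, while the tertiary hydroxyl is too hindered to react at 0 °C and C3 is not involved.

**Step 4**
Reactants: 5 4-iodo-3-methylphenol; 6 benzyl bromide
Product: 7 4-(benzyloxy)-1-iodo-2-methylbenzene
Conditions: K2CO3, DMF, rt
Reagents that add atoms: none
Why: Williamson ether synthesis: the phenoxide formed by K2CO3 is alkylated by the benzylic bromide, and the aryl iodide is inert under these conditions.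

**Step 5**
Reactants: 7 4-(benzyloxy)-1-iodo-2-methylbenzene; 4 (3R,7R,11R)-1-bromo-3,7,11,15-tetramethylhexadecan-3-ol
Product: 8 O-benzyl-(2R,4'R,8'R)-δ-tocopherol, (2R)-6-(benzyloxy)-2,8-dimethyl-2-[(4R,8R)-4,8,12-trimethyltridecyl]-3,4-dihydro-2H-chromene
Conditions: Pd(OAc)2 (10 mol %), XPhos (20 mol %), norbornene (1 equiv), Cs2CO3 (3 equiv), 1,4-dioxane, 100 °C
Reagents that add atoms: none
Why: Proposed new method: zerovalent palladium should insert into the C–I bond of 7, norbornene then carbopalladates the aryl–palladium bond and carbonate-assisted palladation of the only free ortho C–H (the future C4a) gives an aryl–norbornyl palladacycle of divalent palladium, to which the primary C–Br bond of 4 adds to reach tetravalent palladium, and reductive elimination forms C4–C4a. With both ortho positions now occupied, β-carbon elimination expels norbornene, the arylpalladium halide of divalent palladium exchanges halide for the tethered tertiary alkoxide, and C–O reductive elimination from a seven-membered oxapalladacycle forms C8a–O1, so the pyran ring closes in a 6-exo sense at the ipso carbon onto the existing benzene ring. The closest known reaction types are the Catellani ortho-alkylation terminated by ipso C–N or C–O annulation (indolines from bromoalkyl amines, 2,3-dihydrobenzofurans from epoxides) and the palladium-catalysed cyclisation of 2-haloaryl tertiary alcohols to chromans, but their union with a 3-bromo tertiary alcohol to give a chroman has not been shown. No stereocentre is formed: C2 is carried in from 4 and keeps its R configuration because its C–O bond is not broken, and C4' and C8' are remote spectators. The step needs a single alkylation at C4a and C–O coupling at the ipso carbon instead of hydride transfer or a second norbornene insertion; the C8 methyl blocks the other ortho position and forces norbornene out after one alkylation, the alkoxide has no hydrogen on its carbinol carbon so β-hydride elimination is impossible, and the bulky, electron-rich XPhos on a doubly ortho-substituted arylpalladium centre should favour C–O reductive elimination.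

**Step 6**
Reactants: 8 O-benzyl-(2R,4'R,8'R)-δ-tocopherol
Product: 9 δ-tocopherol, (2R)-2,8-dimethyl-2-[(4R,8R)-4,8,12-trimethyltridecyl]-3,4-dihydro-2H-chromen-6-ol
Conditions: H2 (1 atm), Pd on carbon (10 wt %), EtOAc, rt
Reagents that add atoms: none
Why: Hydrogenolysis of a benzyl aryl ether over palladium; the chroman ether, the saturated chain and the three stereocentres are inert to these conditions.

**Compound list**
1 | natural phytol, (2E,7R,11R)-3,7,11,15-tetramethylhexadec-2-en-1-ol | OC/C=C(\C)CCC[C@H](C)CCC[C@H](C)CCCC(C)C | starting material
2 | (2R,3R)-2,3-epoxyphytol, [(2R,3R)-3-methyl-3-[(4R,8R)-4,8,12-trimethyltridecyl]oxiran-2-yl]methanol | O1[C@](C)(CCC[C@H](C)CCC[C@H](C)CCCC(C)C)[C@H]1CO | intermediate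
3 | (3R,7R,11R)-3,7,11,15-tetramethylhexadecane-1,3-diol | O[C@](C)(CCC[C@H](C)CCC[C@H](C)CCCC(C)C)CCO | intermediate
4 | (3R,7R,11R)-1-bromo-3,7,11,15-tetramethylhexadecan-3-ol | O[C@](C)(CCC[C@H](C)CCC[C@H](C)CCCC(C)C)CCBr | intermediate
5 | 4-iodo-3-methylphenol | Cc1cc(O)ccc1I | starting material
6 | benzyl bromide | BrCc1ccccc1 | starting material
7 | 4-(benzyloxy)-1-iodo-2-methylbenzene | Cc1cc(OCc2ccccc2)ccc1I | intermediate
8 | O-benzyl-(2R,4'R,8'R)-δ-tocopherol | Cc1cc(OCc3ccccc3)cc2c1O[C@](C)(CCC[C@H](C)CCC[C@H](C)CCCC(C)C)CC2 | intermediate
9 | (2R,4'R,8'R)-δ-tocopherol | Cc1cc(O)cc2c1O[C@](C)(CCC[C@H](C)CCC[C@H](C)CCCC(C)C)CC2 | target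

**Step count**
Total: 6 steps. Longest linear sequence: 5 steps (steps 1, 2, 3, 5, 6).

**Steps most likely to fail**

Step 5. C–O reductive elimination from the electron-rich (para-benzyloxy) arylpalladium alkoxide may be slower than hydride transfer to the ipso carbon or renewed norbornene insertion, so the chain is attached but the ring stays open. The bromo alcohol may also be consumed by base before it reaches the palladacycle.
Fallback (sets out from 7 and 4, returns at 8): the two bond formations are separated.
- The same ortho-alkylation is run with a hydride donor so that the ipso carbon is reduced on purpose (Pd(OAc)2, tri(2-furyl)phosphine, norbornene, Cs2CO3, HCO2Na, MeCN, 90 °C). This is a known route to meta-substituted arenes and should give (3R,7R,11R)-1-[3-(benzyloxy)-5-methylphenyl]-3,7,11,15-tetramethylhexadecan-3-ol F1.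
- Electrophilic bromination with N-bromosuccinimide in MeCN at 0 °C should enter para to the benzyloxy group, between the methyl group and the chain, to give (3R,7R,11R)-1-[5-(benzyloxy)-2-bromo-3-methylphenyl]-3,7,11,15-tetramethylhexadecan-3-ol F2.
- Intramolecular palladium-catalysed etherification of the aryl bromide with the tertiary alcohol (Pd(OAc)2, 2-(di-tert-butylphosphino)-1,1'-binaphthyl, Cs2CO3, toluene, 80 °C) then forms C8a–O1 and delivers 8.

Step 3. The tertiary hydroxyl may be activated alongside the primary one and eliminate, or it may displace the primary alkoxyphosphonium group to form an oxetane.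
Fallback (sets out from 3, returns at 4): activation and displacement are separated. The primary hydroxyl is sulfonylated selectively (TsCl, pyridine, CH2Cl2, 0 °C) to give (3R,7R,11R)-3-hydroxy-3,7,11,15-tetramethylhexadecyl 4-methylbenzenesulfonate F3, and LiBr in acetone at 50 °C displaces the tosylate to give 4.

Step 2. Hydride may attack after base-induced epoxide migration (Payne-type) or at C3, giving regioisomeric diols.
Fallback (sets out from 2, returns at 3): hydride opening is avoided altogether.
- The primary hydroxyl of 2 is exchanged for iodide (PPh3, I2, imidazole, CH2Cl2, 0 °C) to give (2S,3R)-2-(iodomethyl)-3-methyl-3-[(4R,8R)-4,8,12-trimethyltridecyl]oxirane F4. The spatial arrangement is that of 2; the C2 descriptor changes only because iodine raises the rank of C1.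
- Zn dust in refluxing EtOH triggers reductive ring opening to the tertiary allylic alcohol (3R,7R,11R)-3,7,11,15-tetramethylhexadec-1-en-3-ol F5 without touching the C3–O bond.
- Anti-Markovnikov hydroboration with 9-borabicyclo[3.3.1]nonane in THF gives 9-[(3S,7R,11R)-3-hydroxy-3,7,11,15-tetramethylhexadecyl]-9-borabicyclo[3.3.1]nonane F6 (descriptor change by ranking only), which is oxidised in the same flask with NaOH and H2O2 to diol 3.

**Further compounds**
F1 | step 5 | (3R,7R,11R)-1-[3-(benzyloxy)-5-methylphenyl]-3,7,11,15-tetramethylhexadecan-3-ol | O[C@](C)(CCC[C@H](C)CCC[C@H](C)CCCC(C)C)CCc1cc(C)cc(OCc2ccccc2)c1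
F2 | step 5 | (3R,7R,11R)-1-[5-(benzyloxy)-2-bromo-3-methylphenyl]-3,7,11,15-tetramethylhexadecan-3-ol | O[C@](C)(CCC[C@H](C)CCC[C@H](C)CCCC(C)C)CCc1cc(OCc2ccccc2)cc(C)c1Br
F3 | step 3 | (3R,7R,11R)-3-hydroxy-3,7,11,15-tetramethylhexadecyl 4-methylbenzenesulfonate | O[C@](C)(CCC[C@H](C)CCC[C@H](C)CCCC(C)C)CCOS(=O)(=O)c1ccc(C)cc1
F4 | step 2 | (2S,3R)-2-(iodomethyl)-3-methyl-3-[(4R,8R)-4,8,12-trimethyltridecyl]oxirane | O1[C@](C)(CCC[C@H](C)CCC[C@H](C)CCCC(C)C)[C@H]1CI
F5 | step 2 | (3R,7R,11R)-3,7,11,15-tetramethylhexadec-1-en-3-ol | O[C@](C)(CCC[C@H](C)CCC[C@H](C)CCCC(C)C)C=C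
F6 | step 2 | 9-[(3S,7R,11R)-3-hydroxy-3,7,11,15-tetramethylhexadecyl]-9-borabicyclo[3.3.1]nonane | O[C@](C)(CCC[C@H](C)CCC[C@H](C)CCCC(C)C)CCB1C2CCCC1CCC2
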